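common to all: L 0.25 M; Q 0.300 M; X 13 mM; G 6.2 mM; time 15 min
- ash: temperature 100 °C
- alder: temperature 108 °C
- elm: temperature 116 °C

    L + X ⇌ X + D (K1 = 0.86, k1 = 2.56 L mol⁻¹ s⁻¹, Ea1 = 49.0 kJ mol⁻¹, ΔH1 = 22.0 kJ mol⁻¹)
    G + D ⇌ G.D (K2 = 490 L mol⁻¹, k2 = 56.1 L mol⁻¹ s⁻¹, Ea2 = 66.0 kJ mol⁻¹, ΔH2 = −18.0 kJ mol⁻¹)
    Q + G.D → G + Z (k3 = 0.334 L mol⁻¹ s⁻¹, Ea3 = 62.0 kJ mol⁻¹)
    G → J (k4 = 4.21 × 10⁻⁶ s⁻¹, Ea4 = 122 kJ mol⁻¹)
    (constants at 100 °C)

* which of these there is most of at the end, counted by the L in it, ash (D / Z / L)
* which of these there is most of at the end, counted by the L in it, alder (D / Z / L)
* which of these there is most of at the end, counted by the L in it, elm (D / Z / L)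
* the largest of these amounts at the end, in percent of the L charged, ash
* the largest of these amounts at the end, in percent of the L charged, alder
* the largest of these amounts at the end, in percent of the L charged, elm

- the list of constants is for 100 °C, to be carried to other temperatures by the activation energies and enthalpies

Slowness in this flask is a matter of flows: at the start step 3 can pass at most 37.3 mM min⁻¹, even with the G charged held as G.D, which is less than the 499 mM min⁻¹ of the forward step 1. The binding constant of G times the c(D) that step 1 reaches from the charged L comes to 56.6, so I expect G.D to be the resting state of G while c(D) stands near that level. The rate constant of step 3 times the charged c(G) times the time comes to 1.86 in ash, and this turnover budget is the number I carry.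

My first way keeps G bound throughout. Then c(Q) falls pseudo-first-order with the budget as its exponent, and Z is the charged c(Q) times one minus exp(−budget). Consuming the L charged needs a budget of 1.79.

| flask | temperature | budget | Z by the first way, of the L charged |
|---|---|---|---|
| ash | 100 °C | 1.86 | 101% |
| alder | 108 °C | 2.83 | 113% |
| elm | 116 °C | 4.24 | 118% |

In ash the first way gives more Z than the L charged, so something in it cheats.

My second way writes the balance of L, the limiting reagent: the charge is Z plus G.D plus the pool p, which is c(L) + c(D), and I take step 1 to be at equilibrium, which would put 46.2% of p as D. Let e be the excess of Q, 50.0 mM, and let w be the reciprocal of the binding constant times that share times e, here 0.0883. Letting G.D thin out as D falls and integrating, the budget needed to reach p is ln(charged c(Q)/(p + e)) plus a tail, w times ln[(charged c(L)/charged c(Q))(p + e)/p].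

I try p = 6.25 mM. The tail is 0.178, the need is 1.85, and that lies just under the budget of ash. At that point I reckon G.D at 58.6% of the G charged, so the first way cheats by holding G bound to the end.

Counting p and G.D in the balance, I commit in ash to Z at 96.0%. In alder and in elm the budget exceeds the 1.79 of the first way by more than the tail I reckoned for ash, so there I cap the first way at the charge, as an estimate: Z at 100% in alder and Z at 100% in elm.

The forecast names Z, Z and Z, at 95.5%, 99.8% and 100%, on the ground that “G is nearly saturated as G.D”, with a tail added; its figure for ash is not mine.

The flasks end with Z at 96.1% in ash, Z at 99.9% in alder and Z at >99.9% in elm. G.D in ash stands at 52.7% of the G charged after 15.0 min. A neighbour flask, as ash but with 1.0 M of L, makes Q the smaller charge, and the same budget 1.86 then allows Z of 25.3% of the L charged. In that neighbour G.D stands at 99.3% of the G charged after 15.0 min, and Z ends at 25.3% while L holds 39.9%.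

(The constants belong to no real substance.)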